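**Strategy.** The chain is numbered from the lactone carbonyl (C1) to the CH2 on the furan (C15). Everything rests on cutting C9–C10 and C11–C12. Carbinol C10 sits directly on the trisubstituted C8=C9 alkene and, through methylene C11, on the C12=C13 alkene, so a two-carbon vinyl unit can be inserted between two E-alkenyl partners. In one operation a palladium-induced 1,2-boronate shift unites an E-alkenylboronic ester (C3–C9, already carrying a silylated oxygen on C3), vinyllithium (C10–C11) and an E-alkenyl bromide (C12–C15 plus the furan ring) and sets C10; no ring closes. The γ-lactone ring (O, C1–C4) and C4/C5 follow by Sharpless epoxidation, two-carbon extension and epoxide-opening lactonisation.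

Key step: step 10

Assumption: the (Sp,Sp) antipode of the MandyPhos ligand is taken to give the 10R boronate by analogy with related boronate shifts; if the sense is opposite, the (Rp,Rp) ligand is used with nothing else changed.

Step 1
Reactants: 1 5-bromo-2-methylpent-2-ene; 2 lithium acetylide–ethylenediamine complex
Product: 3 6-methylhept-5-en-1-yne
Conditions: DMSO, 10 °C to rt
Reagents that add atoms: none
Why: SN2 alkylation of an acetylide by a primary homoallylic bromide in a dipolar aprotic solvent is a standard route to terminal alkynes and leaves the trisubstituted alkene alone.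

Step 2
Reactants: 3 6-methylhept-5-en-1-yne
Product: 4 (2E)-2-methylhept-2-en-6-yn-1-ol
Conditions: SeO2 (cat.), t-BuOOH, CH2Cl2, rt
Reagents that add atoms: tert-butyl hydroperoxide, CC(C)(C)OO (oxygen relayed by catalytic SeO2, O=[Se]=O)
Why: Riley-type allylic oxidation (ene reaction then [2,3]-shift) of the only alkene present, a gem-dimethyl trisubstituted one, should hydroxylate the E-methyl group, the terminal alkyne reacting much more slowly.

Step 3
Reactants: 4 (2E)-2-methylhept-2-en-6-yn-1-ol
Product: 5 tert-butyl(dimethyl){[(2E)-2-methylhept-2-en-6-yn-1-yl]oxy}silane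
Conditions: TBSCl, imidazole, CH2Cl2, rt
Reagents that add atoms: tert-butyl(chloro)dimethylsilane, CC(C)(C)[Si](C)(C)Cl
Why: Standard silylation of a primary alcohol gives an ether that tolerates organoaluminium, organolithium and palladium chemistry.

Step 4
Reactants: 5 tert-butyl(dimethyl){[(2E)-2-methylhept-2-en-6-yn-1-yl]oxy}silane; 6 2-isopropoxy-4,4,5,5-tetramethyl-1,3,2-dioxaborolane
Product: 8 tert-butyl(dimethyl){[(2E,6E)-2,6-dimethyl-7-(4,4,5,5-tetramethyl-1,3,2-dioxaborolan-2-yl)hepta-2,6-dien-1-yl]oxy}silane, via alkenylalane 7 (not isolated)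
Conditions: AlMe3, Cp2ZrCl2 (cat.), CH2Cl2, 0 °C to rt; volatiles removed; then 6, THF, 0 °C to rt
Reagents that add atoms: trimethylaluminium, C[Al](C)C
Why: Zirconium-catalysed syn-methylalumination (Negishi carboalumination) puts methyl on the internal and aluminium on the terminal alkyne carbon, which fixes the E geometry of C8=C9, and the alkenyl group then passes from aluminium to boron with retention.

Step 5
Reactants: 9 tetravinylstannane
Product: 10 vinyllithium
Conditions: n-BuLi, pentane, rt; solid filtered under argon, washed, dissolved in THF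
Reagents that add atoms: n-butyllithium, [Li]CCCC
Why: Tin–lithium exchange is driven by precipitation of vinyllithium and gives a halide-free reagent, which the palladium step needs.

Step 6
Reactants: 11 but-2-yn-1-ol
Product: 13 (2E)-3-bromobut-2-en-1-ol, via alkenylzirconocene 12 (not isolated)
Conditions: Cp2Zr(H)Cl (2.2 equiv), THF, 0 °C to rt; then NBS, 0 °C
Reagents that add atoms: N-bromosuccinimide, O=C1CCC(=O)N1Br
Why: Schwartz hydrozirconation adds Zr–H syn with zirconium at the methyl-bearing carbon, away from the bulky zirconium alkoxide formed from the hydroxyl group, and bromination of the C–Zr bond with retention should give the E bromide.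

Step 7
Reactants: 13 (2E)-3-bromobut-2-en-1-ol
Product: 14 (2E)-1,3-dibromobut-2-ene
Conditions: CBr4, PPh3, CH2Cl2, 0 °C
Reagents that add atoms: carbon tetrabromide, BrC(Br)(Br)Br
Why: Appel bromination converts the primary allylic alcohol by SN2 under neutral conditions without touching the vinylic bromide or the alkene geometry.

Step 8
Reactants: 15 furan-3-ylmethanol
Product: 16 3-(chloromethyl)furan
Conditions: SOCl2, pyridine, Et2O, 0 °C
Reagents that add atoms: thionyl chloride, O=S(Cl)Cl
Why: Chlorination through the chlorosulfite in the presence of base spares the acid-sensitive furan; the chloride is used at once.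

Step 9
Reactants: 16 3-(chloromethyl)furan; 14 (2E)-1,3-dibromobut-2-ene
Product: 18 3-[(3E)-4-bromopent-3-en-1-yl]furan, via furylmethyl Grignard reagent 17 (not isolated)
Conditions: Mg, THF, 0 °C to rt; then 14, Li2CuCl4 (cat.), THF, −20 to 0 °C
Reagents that add atoms: none
Why: Copper-catalysed Grignard allylic substitution attacks the primary α-carbon of a γ,γ-disubstituted allyl bromide with retention of alkene geometry, and an allylic C–Br bond reacts far faster than a vinylic one, as in the classical alkylation of 2,3-dibromopropene.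

Step 10
Reactants: 8 tert-butyl(dimethyl){[(2E,6E)-2,6-dimethyl-7-(4,4,5,5-tetramethyl-1,3,2-dioxaborolan-2-yl)hepta-2,6-dien-1-yl]oxy}silane; 10 vinyllithium; 18 3-[(3E)-4-bromopent-3-en-1-yl]furan
Product: 20 tert-butyl(dimethyl){[(2E,6E,8R,10E)-13-(furan-3-yl)-2,6,10-trimethyl-8-(4,4,5,5-tetramethyl-1,3,2-dioxaborolan-2-yl)trideca-2,6,10-trien-1-yl]oxy}silane, via lithium bis(alkenyl)boronate 19 (not isolated)
Conditions: 8, 10, THF, 0 °C to rt; then Pd(OAc)2 (3 mol%), (Sp,Sp)-MandyPhos [2,2′-bis(diarylphosphino)-1,1′-bis(α-dimethylaminobenzyl)ferrocene] (3.6 mol%), KOTf, 18, THF, 60 °C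
Reagents that add atoms: none
Why: Conjunctive cross-coupling: vinyllithium adds to boron of 8 to give four-coordinate boronate 19, zerovalent palladium inserts into the C–Br bond of 18 with retention, and the divalent alkenylpalladium, freed of bromide by KOTf, binds the unhindered vinyl group of 19. This triggers a 1,2-shift of the C9 alkenyl group from boron to C10 anti to palladium (C9–C10), and the alkylpalladium left at C11 reductively eliminates to form C11–C12. The closest known reaction type is the enantioselective palladium-catalysed conjunctive coupling of bis(alkenyl)boronates to allylic boronic esters, here run with an alkenyl bromide as the electrophile. No ring is closed. The only new stereocentre, C10 (R), is set by the chiral diphosphine, since none of the three partners is chiral. The step needs palladium to engage the vinyl group and not the trisubstituted alkenyl group, and to avoid direct Suzuki-type transfer; the steric gap between CH=CH2 and CH=C(CH3)R, the wide-bite-angle ligand and the halide-free vinyllithium should secure this, and both E alkenes are carried through because insertion, migration and elimination are stereoretentive.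

Step 11
Reactants: 20 the C10 pinacol boronic ester
Product: 21 (2E,6E,8R,10E)-1-{[tert-butyl(dimethyl)silyl]oxy}-13-(furan-3-yl)-2,6,10-trimethyltrideca-2,6,10-trien-8-ol
Conditions: NaOH (3 M aq.), H2O2 (30% aq.), THF, 0 °C to rt
Reagents that add atoms: hydrogen peroxide, OO
Why: Alkaline hydroperoxide oxidation of a C–B bond goes by 1,2-migration of carbon to oxygen with retention and without allylic transposition, so 10R is kept.

Step 12
Reactants: 21 the C10 alcohol
Product: 22 (2E,6E,8R,10E)-1-{[tert-butyl(dimethyl)silyl]oxy}-13-(furan-3-yl)-2,6,10-trimethyltrideca-2,6,10-trien-8-yl acetate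
Conditions: Ac2O, pyridine, DMAP (cat.), CH2Cl2, 0 °C to rt
Reagents that add atoms: acetic anhydride, CC(=O)OC(C)=O
Why: Acylation masks the C10 hydroxyl so that it can neither direct epoxidation nor be oxidised later, and an ester is chosen because the final saponification removes it.

Step 13
Reactants: 22 the C10 acetate
Product: 23 (2E,6E,8R,10E)-13-(furan-3-yl)-1-hydroxy-2,6,10-trimethyltrideca-2,6,10-trien-8-yl acetate
Conditions: HF·pyridine, pyridine, THF, 0 °C to rt
Reagents that add atoms: none
Why: Buffered fluoride cleavage of the primary allylic silyl ether leaves the acetate, the furan and the alkenes untouched.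

Step 14
Reactants: 23 the C3 allylic alcohol
Product: 24 [(2R,3R)-3-{(3E,5R,7E)-5-acetoxy-10-(furan-3-yl)-3,7-dimethyldeca-3,7-dien-1-yl}-2-methyloxiran-2-yl]methanol
Conditions: Ti(OiPr)4 (10 mol%), D-(−)-diisopropyl tartrate (12 mol%), t-BuOOH, 4 Å molecular sieves, CH2Cl2, −20 °C
Reagents that add atoms: tert-butyl hydroperoxide, CC(C)(C)OO
Why: Sharpless asymmetric epoxidation acts only on the alkene of the free primary allylic alcohol, and with the D-(−)-tartrate the reagent-controlled facial rule for E-2-methylalk-2-en-1-ols should give the (2R,3R)-epoxide, which sets C5 directly and C4 for later inversion.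

Step 15
Reactants: 24 the epoxy alcohol; 25 ethyl (triphenylphosphoranylidene)acetate
Product: 27 ethyl (2E)-3-[(2R,3R)-3-{(3E,5R,7E)-5-acetoxy-10-(furan-3-yl)-3,7-dimethyldeca-3,7-dien-1-yl}-2-methyloxiran-2-yl]prop-2-enoate, via epoxy aldehyde 26 (not isolated)
Conditions: Dess–Martin periodinane, pyridine, CH2Cl2, 0 °C to rt; then 25, rt
Reagents that add atoms: none
Why: Dess–Martin oxidation gives an α-quaternary epoxy aldehyde that cannot epimerise, and the stabilised ylide added to the same flask brings in C1 and C2 by an E-selective Wittig olefination.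

Step 16
Reactants: 27 the epoxy enoate
Product: 28 ethyl 3-[(2R,3R)-3-{(3E,5R,7E)-5-acetoxy-10-(furan-3-yl)-3,7-dimethyldeca-3,7-dien-1-yl}-2-methyloxiran-2-yl]propanoate
Conditions: 2-nitrobenzenesulfonohydrazide, Et3N, CH2Cl2, rt
Reagents that add atoms: none
Why: Diimide reduction, a concerted syn transfer of two hydrogens, should saturate the disubstituted conjugated C2=C3 alkene much faster than the three trisubstituted alkenes and, unlike hydride or catalytic hydrogenation, neither opens the allylic epoxide nor reduces the furan.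

Step 17
Reactants: 28 the saturated epoxy ester
Product: 30 (5S)-5-[(1R,4E,6R,8E)-11-(furan-3-yl)-1,6-dihydroxy-4,8-dimethylundeca-4,8-dien-1-yl]-5-methyloxolan-2-one (target), via epoxy hydroxy acid 29 (not isolated)
Conditions: LiOH, THF/MeOH/H2O, 0 °C to rt; then 0.5 M HCl to pH 3–4, CH2Cl2, rt
Reagents that add atoms: lithium hydroxide, [Li+].[OH-] (one oxygen of the lactone)
Why: Saponification frees the carboxylic acid and the C10 hydroxyl, and on acidification the acid opens the epoxide by 5-exo attack at tertiary C4 with inversion (epoxide-opening lactonisation), closing the γ-lactone and leaving the epoxide oxygen as the C5 hydroxyl with retention, which gives 4S,5R.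

**Compound list**

1 | 5-bromo-2-methylpent-2-ene | CC(C)=CCCBr | starting material
2 | lithium acetylide–ethylenediamine complex | [Li]C#C.NCCN | starting material
3 | 6-methylhept-5-en-1-yne | C#CCCC=C(C)C | intermediate
4 | (2E)-2-methylhept-2-en-6-yn-1-ol | OC/C(C)=C/CCC#C | intermediate
5 | tert-butyl(dimethyl){[(2E)-2-methylhept-2-en-6-yn-1-yl]oxy}silane | CC(C)(C)[Si](C)(C)OC/C(C)=C/CCC#C | intermediate
6 | 2-isopropoxy-4,4,5,5-tetramethyl-1,3,2-dioxaborolane | CC(C)OB1OC(C)(C)C(C)(C)O1 | starting material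
7 | [(1E,5E)-7-{[tert-butyl(dimethyl)silyl]oxy}-2,6-dimethylhepta-1,5-dien-1-yl](dimethyl)alumane | CC(C)(C)[Si](C)(C)OC/C(C)=C/CC/C(C)=C/[Al](C)C | intermediate
8 | tert-butyl(dimethyl){[(2E,6E)-2,6-dimethyl-7-(4,4,5,5-tetramethyl-1,3,2-dioxaborolan-2-yl)hepta-2,6-dien-1-yl]oxy}silane | CC(C)(C)[Si](C)(C)OC/C(C)=C/CC/C(C)=C/B1OC(C)(C)C(C)(C)O1 | intermediate
9 | tetravinylstannane | C=C[Sn](C=C)(C=C)C=C | starting material
10 | vinyllithium | [Li]C=C | intermediate
11 | but-2-yn-1-ol | CC#CCO | starting material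
12 | [(2E)-4-{[chloridobis(cyclopentadienyl)zirconio]oxy}but-2-en-2-yl]chloridobis(cyclopentadienyl)zirconium | C/C(=C\CO[Zr](Cl)(C1C=CC=C1)C1C=CC=C1)[Zr](Cl)(C1C=CC=C1)C1C=CC=C1 | intermediate
13 | (2E)-3-bromobut-2-en-1-ol | Br/C(C)=C/CO | intermediate
14 | (2E)-1,3-dibromobut-2-ene | Br/C(C)=C/CBr | intermediate
15 | furan-3-ylmethanol | OCc1ccoc1 | starting material
16 | 3-(chloromethyl)furan | ClCc1ccoc1 | intermediate
17 | (furan-3-ylmethyl)magnesium chloride | Cl[Mg]Cc1ccoc1 | intermediate
18 | 3-[(3E)-4-bromopent-3-en-1-yl]furan | Br/C(C)=C/CCc1ccoc1 | intermediate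
19 | lithium [(1E,5E)-7-{[tert-butyl(dimethyl)silyl]oxy}-2,6-dimethylhepta-1,5-dien-1-yl](ethenyl)(pinacolato)borate | [Li+].CC(C)(C)[Si](C)(C)OC/C(C)=C/CC/C(C)=C/[B-]1(C=C)OC(C)(C)C(C)(C)O1 | intermediate
20 | tert-butyl(dimethyl){[(2E,6E,8R,10E)-13-(furan-3-yl)-2,6,10-trimethyl-8-(4,4,5,5-tetramethyl-1,3,2-dioxaborolan-2-yl)trideca-2,6,10-trien-1-yl]oxy}silane | CC(C)(C)[Si](C)(C)OC/C(C)=C/CC/C(C)=C/[C@H](B1OC(C)(C)C(C)(C)O1)C/C(C)=C/CCc1ccoc1 | intermediate
21 | (2E,6E,8R,10E)-1-{[tert-butyl(dimethyl)silyl]oxy}-13-(furan-3-yl)-2,6,10-trimethyltrideca-2,6,10-trien-8-ol | CC(C)(C)[Si](C)(C)OC/C(C)=C/CC/C(C)=C/[C@H](O)C/C(C)=C/CCc1ccoc1 | intermediate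
22 | (2E,6E,8R,10E)-1-{[tert-butyl(dimethyl)silyl]oxy}-13-(furan-3-yl)-2,6,10-trimethyltrideca-2,6,10-trien-8-yl acetate | CC(C)(C)[Si](C)(C)OC/C(C)=C/CC/C(C)=C/[C@H](OC(C)=O)C/C(C)=C/CCc1ccoc1 | intermediate
23 | (2E,6E,8R,10E)-13-(furan-3-yl)-1-hydroxy-2,6,10-trimethyltrideca-2,6,10-trien-8-yl acetate | OC/C(C)=C/CC/C(C)=C/[C@H](OC(C)=O)C/C(C)=C/CCc1ccoc1 | intermediate
24 | [(2R,3R)-3-{(3E,5R,7E)-5-acetoxy-10-(furan-3-yl)-3,7-dimethyldeca-3,7-dien-1-yl}-2-methyloxiran-2-yl]methanol | OC[C@@]1(C)O[C@@H]1CC/C(C)=C/[C@H](OC(C)=O)C/C(C)=C/CCc1ccoc1 | intermediate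
25 | ethyl (triphenylphosphoranylidene)acetate | CCOC(=O)C=P(c1ccccc1)(c1ccccc1)c1ccccc1 | starting material
26 | (2S,3R)-3-{(3E,5R,7E)-5-acetoxy-10-(furan-3-yl)-3,7-dimethyldeca-3,7-dien-1-yl}-2-methyloxirane-2-carbaldehyde | O=C[C@@]1(C)O[C@@H]1CC/C(C)=C/[C@H](OC(C)=O)C/C(C)=C/CCc1ccoc1 | intermediate
27 | ethyl (2E)-3-[(2R,3R)-3-{(3E,5R,7E)-5-acetoxy-10-(furan-3-yl)-3,7-dimethyldeca-3,7-dien-1-yl}-2-methyloxiran-2-yl]prop-2-enoate | CCOC(=O)/C=C/[C@@]1(C)O[C@@H]1CC/C(C)=C/[C@H](OC(C)=O)C/C(C)=C/CCc1ccoc1 | intermediate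
28 | ethyl 3-[(2R,3R)-3-{(3E,5R,7E)-5-acetoxy-10-(furan-3-yl)-3,7-dimethyldeca-3,7-dien-1-yl}-2-methyloxiran-2-yl]propanoate | CCOC(=O)CC[C@@]1(C)O[C@@H]1CC/C(C)=C/[C@H](OC(C)=O)C/C(C)=C/CCc1ccoc1 | intermediate
29 | 3-[(2R,3R)-3-{(3E,5R,7E)-10-(furan-3-yl)-5-hydroxy-3,7-dimethyldeca-3,7-dien-1-yl}-2-methyloxiran-2-yl]propanoic acid | OC(=O)CC[C@@]1(C)O[C@@H]1CC/C(C)=C/[C@H](O)C/C(C)=C/CCc1ccoc1 | intermediate
30 | (5S)-5-[(1R,4E,6R,8E)-11-(furan-3-yl)-1,6-dihydroxy-4,8-dimethylundeca-4,8-dien-1-yl]-5-methyloxolan-2-one | C/C(=C\[C@H](O)C/C(C)=C/CCc1ccoc1)CC[C@@H](O)[C@]1(C)CCC(=O)O1 | target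

**Step count.** Total: 17 steps. Longest linear sequence: 12 steps (steps 1–4 and 10–17).

**Steps most likely to fail**

1. Step 10. Direct transfer of an alkenyl group from boron to palladium may outrun the 1,2-shift, bromide may slow the cationic palladium pathway, or facial control at C10 may be insufficient. The fallback builds C9–C10 by carbonyl addition; it sets out from 18 and 5 and returns at 21. Bromide 18 undergoes bromine–lithium exchange (t-BuLi, Et2O, −78 °C) and opens ethylene oxide (BF3·OEt2) to give (3E)-6-(furan-3-yl)-3-methylhex-3-en-1-ol F1. Dess–Martin oxidation gives (3E)-6-(furan-3-yl)-3-methylhex-3-enal F2, used crude. Alkenylalane 7, made from 5 as in step 4 and converted to its lithium alanate with n-BuLi, adds to F2 to give (2E,6E,10E)-1-{[tert-butyl(dimethyl)silyl]oxy}-13-(furan-3-yl)-2,6,10-trimethyltrideca-2,6,10-trien-8-ol F3 as both C8 epimers. Oxidation with MnO2 gives (2E,6E,10E)-1-{[tert-butyl(dimethyl)silyl]oxy}-13-(furan-3-yl)-2,6,10-trimethyltrideca-2,6,10-trien-8-one F4. Corey–Bakshi–Shibata reduction with the (S)-methyl oxazaborolidine and catecholborane, the alkenyl group acting as the large substituent, should then give 21.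

2. Step 16. Diimide transfer to the conjugated alkene may be slow, so that forcing it begins to saturate the trisubstituted alkenes or leaves starting enoate. The fallback brings in C1–C2 by alkylation in place of olefination and reduction; it sets out from 24 and returns at 30. Epoxy alcohol 24 is converted (I2, PPh3, imidazole) into (3E,5R,7E)-10-(furan-3-yl)-1-[(2R,3S)-3-(iodomethyl)-3-methyloxiran-2-yl]-3,7-dimethyldeca-3,7-dien-5-yl acetate F5. Sodium dimethyl malonate (NaH, THF/DMF) displaces iodide to give dimethyl 2-{[(2R,3R)-3-{(3E,5R,7E)-5-acetoxy-10-(furan-3-yl)-3,7-dimethyldeca-3,7-dien-1-yl}-2-methyloxiran-2-yl]methyl}propanedioate F6. LiOH then mild acid removes the three ester groups and closes the lactone to (5S)-5-[(1R,4E,6R,8E)-11-(furan-3-yl)-1,6-dihydroxy-4,8-dimethylundeca-4,8-dien-1-yl]-5-methyl-2-oxooxolane-3-carboxylic acid F7. Heating in toluene decarboxylates F7 to 30.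

3. Step 9. Homocoupling during Grignard formation, attack at the γ-carbon of the allyl bromide, or copper-mediated attack on the vinylic bromide may erode the coupling. The fallback makes the bromoalkene last, from an alkyne; it sets out from 16 and returns at 18. Chloride 16 is alkylated with 3-lithio-1-(trimethylsilyl)propyne (THF, −78 °C) to give [4-(furan-3-yl)but-1-yn-1-yl](trimethyl)silane F8. K2CO3 in MeOH gives 3-(but-3-yn-1-yl)furan F9, and n-BuLi then MeI gives 3-(pent-3-yn-1-yl)furan F10. Hydrozirconation with excess Cp2Zr(H)Cl, equilibrated so that zirconium sits next to the methyl group, followed by NBS gives 18.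

**Further compounds**

F1 | step 10 | (3E)-6-(furan-3-yl)-3-methylhex-3-en-1-ol | OCC/C(C)=C/CCc1ccoc1
F2 | step 10 | (3E)-6-(furan-3-yl)-3-methylhex-3-enal | O=CC/C(C)=C/CCc1ccoc1
F3 | step 10 | (2E,6E,10E)-1-{[tert-butyl(dimethyl)silyl]oxy}-13-(furan-3-yl)-2,6,10-trimethyltrideca-2,6,10-trien-8-ol (both C8 epimers) | CC(C)(C)[Si](C)(C)OC/C(C)=C/CC/C(C)=C/C(O)C/C(C)=C/CCc1ccoc1
F4 | step 10 | (2E,6E,10E)-1-{[tert-butyl(dimethyl)silyl]oxy}-13-(furan-3-yl)-2,6,10-trimethyltrideca-2,6,10-trien-8-one | CC(C)(C)[Si](C)(C)OC/C(C)=C/CC/C(C)=C/C(=O)C/C(C)=C/CCc1ccoc1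
F5 | step 16 | (3E,5R,7E)-10-(furan-3-yl)-1-[(2R,3S)-3-(iodomethyl)-3-methyloxiran-2-yl]-3,7-dimethyldeca-3,7-dien-5-yl acetate | IC[C@@]1(C)O[C@@H]1CC/C(C)=C/[C@H](OC(C)=O)C/C(C)=C/CCc1ccoc1
F6 | step 16 | dimethyl 2-{[(2R,3R)-3-{(3E,5R,7E)-5-acetoxy-10-(furan-3-yl)-3,7-dimethyldeca-3,7-dien-1-yl}-2-methyloxiran-2-yl]methyl}propanedioate | COC(=O)C(C[C@@]1(C)O[C@@H]1CC/C(C)=C/[C@H](OC(C)=O)C/C(C)=C/CCc1ccoc1)C(=O)OC
F7 | step 16 | (5S)-5-[(1R,4E,6R,8E)-11-(furan-3-yl)-1,6-dihydroxy-4,8-dimethylundeca-4,8-dien-1-yl]-5-methyl-2-oxooxolane-3-carboxylic acid (C3 epimers) | C/C(=C\[C@H](O)C/C(C)=C/CCc1ccoc1)CC[C@@H](O)[C@]1(C)CC(C(O)=O)C(=O)O1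
F8 | step 9 | [4-(furan-3-yl)but-1-yn-1-yl](trimethyl)silane | C[Si](C)(C)C#CCCc1ccoc1
F9 | step 9 | 3-(but-3-yn-1-yl)furan | C#CCCc1ccoc1
F10 | step 9 | 3-(pent-3-yn-1-yl)furan | CC#CCCc1ccoc1
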